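**Retrosynthetic overview**

1. The last skeletal bond is C5'–C4' (side chain numbered C1'–C13' from C2 of the chromene). It is made together with C6'–C7' and the C6' stereocentre in a three-component enantioselective conjunctive cross-coupling: dienyl boronate 21 plus vinyllithium gives borate 22, which couples with alkenyl bromide 17 under chiral palladium catalysis. Oxidation in the same flask puts OH on C6', and desilylation ends the route.
2. Enabling feature: the carbinol C6' lies between an alkenyl carbon (C7' of C7'=C8') and a CH2 (C5') bonded to the sp2 carbon C4'. This is the footprint of a vinylboron unit (C6' = boron-bearing carbon, C5' = former vinyl terminus) that has taken up a migrating alkenyl group and an alkenyl electrophile.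
3. Bromide 17: (R)-linalool supplies C2 with its methyl group, C3, C4 and C1'–C3'. Hydroboration/Suzuki coupling joins it to arene 5. The pyran ring (ring B, O1–C8a bond) is the only ring closed (step 5); benzene ring A is bought. The prenyl end is cut back and rebuilt as the (E)-bromoalkene, and C3=C4 is introduced last by dehydrogenation.
4. Boronate 21: acetylide alkylation, then zirconium-catalysed methylalumination/borylation of 6-methylhept-5-en-1-yne.

Key step: step 13

Remark: commercial (R)-(−)-linalool is used as bought, so the enantiomeric purity at C2 of the target is that of this starting material.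

**Route**

Step 1
Reactants: 1 4-amino-3-methylphenol
Product: 2 2-methyl-4-{[tri(propan-2-yl)silyl]oxy}aniline
Conditions: TIPSCl, imidazole, DMF, 0 °C to rt
Reagents that add atoms: chlorotri(propan-2-yl)silane (TIPSCl), CC(C)[Si](Cl)(C(C)C)C(C)C
Why: Imidazole-promoted silyl ether formation should take the phenol selectively because any N–Si bond is lost on aqueous work-up, and the bulky aryl silyl ether is chosen to survive the bases, organolithiums and DDQ used later and to leave with fluoride at the end.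

Step 2
Reactants: 2 2-methyl-4-{[tri(propan-2-yl)silyl]oxy}aniline
Product: 3 2-iodo-6-methyl-4-{[tri(propan-2-yl)silyl]oxy}aniline
Conditions: N-iodosuccinimide, MeCN, 0 °C, dark
Reagents that add atoms: N-iodosuccinimide, O=C1CCC(=O)N1I
Why: Electrophilic aromatic iodination should be directed by the amino group, the strongest donor on the ring, to its only free ortho position, the para position being occupied.

Step 3
Reactants: 3 2-iodo-6-methyl-4-{[tri(propan-2-yl)silyl]oxy}aniline
Product: 5 (4-bromo-3-iodo-5-methylphenoxy)tri(propan-2-yl)silane, via arenediazonium bromide 4 (not isolated)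
Conditions: t-BuONO, CuBr2, MeCN, 0 °C to rt
Reagents that add atoms: tert-butyl nitrite, CC(C)(C)ON=O (second nitrogen of 4 only); CuBr2, Br[Cu]Br
Why: Sandmeyer bromination under non-aqueous diazotisation should replace the amino group by bromine without touching the silyl ether or the iodide, giving an arene whose two halogens differ enough for sequential coupling.

Step 4
Reactants: 5 (4-bromo-3-iodo-5-methylphenoxy)tri(propan-2-yl)silane; 6 (R)-(−)-linalool, (3R)-3,7-dimethylocta-1,6-dien-3-ol
Product: 8 (3R)-1-(2-bromo-3-methyl-5-{[tri(propan-2-yl)silyl]oxy}phenyl)-3,7-dimethyloct-6-en-3-ol, via B-alkyl-9-BBN borane 7 (not isolated)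
Conditions: 6, 9-BBN, THF, 0 °C to rt; then 5, PdCl2(dppf) (5 mol %), K3PO4 (aq), DMF, rt to 40 °C
Reagents that add atoms: 9-borabicyclo[3.3.1]nonane, B1C2CCCC1CCC2 (boron unit of 7 only)
Why: 9-BBN should hydroborate only the monosubstituted vinyl group (anti-Markovnikov, the trisubstituted alkene being far slower), and the B-alkyl Suzuki–Miyaura coupling should take the C–I bond in preference to the flanked C–Br bond; the carbinol stereocentre is a spectator.

Step 5
Reactants: 8 (3R)-1-(2-bromo-3-methyl-5-{[tri(propan-2-yl)silyl]oxy}phenyl)-3,7-dimethyloct-6-en-3-ol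
Product: 9 tri(propan-2-yl){[(2R)-2,8-dimethyl-2-(4-methylpent-3-en-1-yl)-3,4-dihydro-2H-chromen-6-yl]oxy}silane
Conditions: Pd(OAc)2 (3 mol %), rac-2-(di-tert-butylphosphino)-1,1'-binaphthyl (4 mol %), Cs2CO3, toluene, 80 °C
Reagents that add atoms: none
Why: Intramolecular Buchwald–Hartwig C–O coupling of the aryl bromide with the tertiary alcohol, whose alkoxide cannot undergo β-hydride elimination, should close the six-membered pyran ring at O1–C8a, and because the C2–O bond is never broken the linalool configuration is carried over as 2R.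

Step 6
Reactants: 9 tri(propan-2-yl){[(2R)-2,8-dimethyl-2-(4-methylpent-3-en-1-yl)-3,4-dihydro-2H-chromen-6-yl]oxy}silane
Product: 11 3-[(2S)-2,8-dimethyl-6-{[tri(propan-2-yl)silyl]oxy}-3,4-dihydro-2H-chromen-2-yl]propanal, via vicinal diol 10 (not isolated)
Conditions: OsO4 (2 mol %), NaIO4 (4 equiv), 2,6-lutidine, 1,4-dioxane/H2O, rt
Reagents that add atoms: osmium tetroxide, O=[Os](=O)(=O)=O; sodium periodate, [Na+].[O-]I(=O)(=O)=O
Why: Lemieux–Johnson oxidative cleavage should dihydroxylate the electron-rich trisubstituted alkene and cleave the diol to the aldehyde while the aryl ether ring stays inert; the descriptor at C2 changes to S only because the CIP priorities change.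

Step 7
Reactants: 11 3-[(2S)-2,8-dimethyl-6-{[tri(propan-2-yl)silyl]oxy}-3,4-dihydro-2H-chromen-2-yl]propanal
Product: 12 {[(2R)-2-(4,4-dibromobut-3-en-1-yl)-2,8-dimethyl-3,4-dihydro-2H-chromen-6-yl]oxy}tri(propan-2-yl)silane
Conditions: CBr4, PPh3, CH2Cl2, 0 °C
Reagents that add atoms: tetrabromomethane, BrC(Br)(Br)Br
Why: Ramirez dibromo-olefination (first stage of the Corey–Fuchs sequence) is a Wittig-type reaction that works reliably on unhindered aliphatic aldehydes under neutral conditions.

Step 8
Reactants: 12 {[(2R)-2-(4,4-dibromobut-3-en-1-yl)-2,8-dimethyl-3,4-dihydro-2H-chromen-6-yl]oxy}tri(propan-2-yl)silane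
Product: 14 {[(2R)-2,8-dimethyl-2-(pent-3-yn-1-yl)-3,4-dihydro-2H-chromen-6-yl]oxy}tri(propan-2-yl)silane, via lithium acetylide 13 (not isolated)
Conditions: n-BuLi (2.2 equiv), THF, −78 °C to 0 °C; then MeI, −78 °C to rt
Reagents that add atoms: n-butyllithium, CCCC[Li] (lithium of 13 only); iodomethane, CI
Why: In the second stage of the Corey–Fuchs sequence, bromine–lithium exchange and Fritsch–Buttenberg–Wiechell rearrangement should give the lithium acetylide, which is C-methylated in the same flask; the aryl silyl ether tolerates n-BuLi at low temperature.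

Step 9
Reactants: 14 {[(2R)-2,8-dimethyl-2-(pent-3-yn-1-yl)-3,4-dihydro-2H-chromen-6-yl]oxy}tri(propan-2-yl)silane
Product: 16 {[(2R)-2-[(3E)-4-bromopent-3-en-1-yl]-2,8-dimethyl-3,4-dihydro-2H-chromen-6-yl]oxy}tri(propan-2-yl)silane, via alkenylzirconocene chloride 15 (not isolated)
Conditions: Cp2Zr(H)Cl (2 equiv), THF, 50 °C; then N-bromosuccinimide, 0 °C
Reagents that add atoms: zirconocene chloride hydride Cp2Zr(H)Cl, [H][Zr](Cl)(C1C=CC=C1)C1C=CC=C1 (zirconium unit of 15 only); N-bromosuccinimide, O=C1CCC(=O)N1Br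
Why: Hydrozirconation with the Schwartz reagent is a syn addition, and with excess reagent and gentle heating the regioisomers should equilibrate to the one with zirconium on the less hindered, methyl-bearing alkyne carbon, so that bromination with retention gives the (E)-2-bromoalkene with bromine trans to the chain.

Step 10
Reactants: 16 {[(2R)-2-[(3E)-4-bromopent-3-en-1-yl]-2,8-dimethyl-3,4-dihydro-2H-chromen-6-yl]oxy}tri(propan-2-yl)silane
Product: 17 {[(2R)-2-[(3E)-4-bromopent-3-en-1-yl]-2,8-dimethyl-2H-chromen-6-yl]oxy}tri(propan-2-yl)silane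
Conditions: DDQ (1.3 equiv), benzene, 80 °C, dark
Reagents that add atoms: none
Why: DDQ dehydrogenation of an oxygenated 2,2-dialkylchromane should proceed by hydride abstraction from benzylic C4 (cation stabilised by O1 through C8a) and loss of the C3 proton; C2 has no hydrogen, and short heating in the dark is meant to prevent erosion of C2 by reversible electrocyclic opening of the 2H-pyran ring.

Step 11
Reactants: 18 5-bromo-2-methylpent-2-ene
Product: 19 6-methylhept-5-en-1-yne
Conditions: lithium acetylide–ethylenediamine complex, DMSO, 10 °C to rt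
Reagents that add atoms: lithium acetylide–ethylenediamine complex, [Li]C#C.NCCN
Why: SN2 alkylation of acetylide by an unhindered primary bromide in a dipolar aprotic solvent is a standard terminal alkyne synthesis.

Step 12
Reactants: 19 6-methylhept-5-en-1-yne
Product: 21 2-[(1E)-2,6-dimethylhepta-1,5-dien-1-yl]-4,4,5,5-tetramethyl-1,3,2-dioxaborolane, via alkenyldimethylalane 20 (not isolated)
Conditions: Me3Al (2 equiv), Cp2ZrCl2 (20 mol %), CH2Cl2, 0 °C to rt; then 2-isopropoxy-4,4,5,5-tetramethyl-1,3,2-dioxaborolane, 0 °C to rt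
Reagents that add atoms: trimethylaluminium, C[Al](C)C; 2-isopropoxy-4,4,5,5-tetramethyl-1,3,2-dioxaborolane, CC(C)OB1OC(C)(C)C(C)(C)O1
Why: Negishi zirconium-catalysed carboalumination adds methyl and aluminium syn across the terminal alkyne with aluminium on the terminal carbon, which fixes the E geometry of C7'=C8', and aluminium-to-boron exchange with the alkoxyboronate should occur with retention; the trisubstituted alkene does not react.

Step 13
Reactants: 17 {[(2R)-2-[(3E)-4-bromopent-3-en-1-yl]-2,8-dimethyl-2H-chromen-6-yl]oxy}tri(propan-2-yl)silane; 21 2-[(1E)-2,6-dimethylhepta-1,5-dien-1-yl]-4,4,5,5-tetramethyl-1,3,2-dioxaborolane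
Product: 24 (3E,6R,7E)-1-[(2R)-2,8-dimethyl-6-{[tri(propan-2-yl)silyl]oxy}-2H-chromen-2-yl]-4,8,12-trimethyltrideca-3,7,11-trien-6-ol, via lithium vinylborate complex 22 (not isolated), via allylic pinacol boronate 23 (not isolated)
Conditions: 21 (1.3 equiv), vinyllithium (1.3 equiv, halide-free, made beforehand from tetravinylstannane and n-BuLi), THF, 0 °C to rt; then 17, Pd(OAc)2 (3 mol %), (Sp,Sp)-1,1'-bis[bis(4-methoxy-3,5-dimethylphenyl)phosphino]-2,2'-bis[(R)-α-(dimethylamino)benzyl]ferrocene (3.6 mol %), KOTf (2 equiv), THF, 60 °C, dark; then NaBO3·4H2O, THF/H2O, rt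
Reagents that add atoms: vinyllithium, [Li]C=C; sodium perborate, [Na+].[O-]OB=O
Why: Vinyllithium adds to boron of 21 to give the four-coordinate borate 22; oxidative addition of the C–Br bond of 17 to zerovalent palladium and bromide abstraction by KOTf give a cationic alkenyl complex of divalent palladium that binds the unsubstituted vinyl group of 22, whereupon the dienyl group shifts from boron to the inner vinyl carbon (the future C6') anti to the metal while palladium takes the terminal carbon (C5'), and reductive elimination makes the C5'–C4' bond. The closest known reaction type is the enantioselective palladium-catalysed conjunctive cross-coupling of bis(alkenyl)borates with C(sp2) electrophiles (a metal-induced 1,2-metallate rearrangement), which activates the less substituted alkene, lets the more substituted alkenyl group migrate and delivers secondary allylic boronates. No ring is closed. The only new stereocentre, C6', is set under catalyst control by the chiral ferrocenyl diphosphine, which differentiates the two faces of the palladium-bound vinylborate; the ligand antipode that leads to 6'R is to be fixed in a trial run with 2-bromopropene (Mosher ester analysis), the remote C2 centre should not interfere, and perborate then replaces boron by hydroxyl with retention. The step needs chemoselectivity (metallate shift instead of direct alkenyl transfer to palladium or β-hydride elimination, secured by the bidentate ligand and the absence of base) and site selectivity (secured because only the vinyl group of 22 is unhindered enough to bind palladium and only 17 carries a C–Br bond). Both trisubstituted alkenes should keep their E geometry, since migration, oxidative addition and reductive elimination all proceed with retention at sp2 carbon.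

Step 14
Reactants: 24 (3E,6R,7E)-1-[(2R)-2,8-dimethyl-6-{[tri(propan-2-yl)silyl]oxy}-2H-chromen-2-yl]-4,8,12-trimethyltrideca-3,7,11-trien-6-ol
Product: 25 (2R)-2-[(3E,6R,7E)-6-hydroxy-4,8,12-trimethyltrideca-3,7,11-trien-1-yl]-2,8-dimethyl-2H-chromen-6-ol
Conditions: Bu4NF, AcOH (1:1), THF, 0 °C, dark, under argon
Reagents that add atoms: none
Why: Fluoride-induced cleavage of the aryl silyl ether, buffered with acetic acid so that the electron-rich phenol is released as the neutral phenol, should leave the allylic alcohol, the three trisubstituted alkenes and the chromene untouched.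

**Compound list**

1 | 4-amino-3-methylphenol | Cc1cc(O)ccc1N | starting material
2 | 2-methyl-4-{[tri(propan-2-yl)silyl]oxy}aniline | Cc1cc(O[Si](C(C)C)(C(C)C)C(C)C)ccc1N | intermediate
3 | 2-iodo-6-methyl-4-{[tri(propan-2-yl)silyl]oxy}aniline | Cc1cc(O[Si](C(C)C)(C(C)C)C(C)C)cc(I)c1N | intermediate
4 | 2-iodo-6-methyl-4-{[tri(propan-2-yl)silyl]oxy}benzenediazonium bromide | Cc1cc(O[Si](C(C)C)(C(C)C)C(C)C)cc(I)c1[N+]#N.[Br-] | intermediate (not isolated)
5 | (4-bromo-3-iodo-5-methylphenoxy)tri(propan-2-yl)silane | Cc1cc(O[Si](C(C)C)(C(C)C)C(C)C)cc(I)c1Br | intermediate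
6 | (R)-(−)-linalool, (3R)-3,7-dimethylocta-1,6-dien-3-ol | C=C[C@](C)(O)CCC=C(C)C | starting material
7 | (3S)-1-(9-borabicyclo[3.3.1]nonan-9-yl)-3,7-dimethyloct-6-en-3-ol | CC(C)=CCC[C@@](C)(O)CCB1C2CCCC1CCC2 | intermediate (not isolated)
8 | (3R)-1-(2-bromo-3-methyl-5-{[tri(propan-2-yl)silyl]oxy}phenyl)-3,7-dimethyloct-6-en-3-ol | Cc1cc(O[Si](C(C)C)(C(C)C)C(C)C)cc(CC[C@](C)(O)CCC=C(C)C)c1Br | intermediate
9 | tri(propan-2-yl){[(2R)-2,8-dimethyl-2-(4-methylpent-3-en-1-yl)-3,4-dihydro-2H-chromen-6-yl]oxy}silane | Cc1cc(O[Si](C(C)C)(C(C)C)C(C)C)cc2CC[C@@](C)(CCC=C(C)C)Oc12 | intermediate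
10 | 5-[(2S)-2,8-dimethyl-6-{[tri(propan-2-yl)silyl]oxy}-3,4-dihydro-2H-chromen-2-yl]-2-methylpentane-2,3-diol (both C3 epimers) | Cc1cc(O[Si](C(C)C)(C(C)C)C(C)C)cc2CC[C@@](C)(CCC(O)C(C)(C)O)Oc12 | intermediate (not isolated)
11 | 3-[(2S)-2,8-dimethyl-6-{[tri(propan-2-yl)silyl]oxy}-3,4-dihydro-2H-chromen-2-yl]propanal | Cc1cc(O[Si](C(C)C)(C(C)C)C(C)C)cc2CC[C@@](C)(CCC=O)Oc12 | intermediate
12 | {[(2R)-2-(4,4-dibromobut-3-en-1-yl)-2,8-dimethyl-3,4-dihydro-2H-chromen-6-yl]oxy}tri(propan-2-yl)silane | Cc1cc(O[Si](C(C)C)(C(C)C)C(C)C)cc2CC[C@@](C)(CCC=C(Br)Br)Oc12 | intermediate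
13 | {4-[(2R)-2,8-dimethyl-6-{[tri(propan-2-yl)silyl]oxy}-3,4-dihydro-2H-chromen-2-yl]but-1-yn-1-yl}lithium | Cc1cc(O[Si](C(C)C)(C(C)C)C(C)C)cc2CC[C@@](C)(CCC#C[Li])Oc12 | intermediate (not isolated)
14 | {[(2R)-2,8-dimethyl-2-(pent-3-yn-1-yl)-3,4-dihydro-2H-chromen-6-yl]oxy}tri(propan-2-yl)silane | Cc1cc(O[Si](C(C)C)(C(C)C)C(C)C)cc2CC[C@@](C)(CCC#CC)Oc12 | intermediate
15 | chlorobis(cyclopentadienyl){(2E)-5-[(2R)-2,8-dimethyl-6-{[tri(propan-2-yl)silyl]oxy}-3,4-dihydro-2H-chromen-2-yl]pent-2-en-2-yl}zirconium | Cc1cc(O[Si](C(C)C)(C(C)C)C(C)C)cc2CC[C@@](C)(CC/C=C(\C)[Zr](Cl)(C3C=CC=C3)C3C=CC=C3)Oc12 | intermediate (not isolated)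
16 | {[(2R)-2-[(3E)-4-bromopent-3-en-1-yl]-2,8-dimethyl-3,4-dihydro-2H-chromen-6-yl]oxy}tri(propan-2-yl)silane | Cc1cc(O[Si](C(C)C)(C(C)C)C(C)C)cc2CC[C@@](C)(CC/C=C(\C)Br)Oc12 | intermediate
17 | {[(2R)-2-[(3E)-4-bromopent-3-en-1-yl]-2,8-dimethyl-2H-chromen-6-yl]oxy}tri(propan-2-yl)silane | Cc1cc(O[Si](C(C)C)(C(C)C)C(C)C)cc2C=C[C@@](C)(CC/C=C(\C)Br)Oc12 | intermediate
18 | 5-bromo-2-methylpent-2-ene | CC(C)=CCCBr | starting material
19 | 6-methylhept-5-en-1-yne | CC(C)=CCCC#C | intermediate
20 | [(1E)-2,6-dimethylhepta-1,5-dien-1-yl]dimethylalumane | CC(C)=CCC/C(C)=C/[Al](C)C | intermediate (not isolated)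
21 | 2-[(1E)-2,6-dimethylhepta-1,5-dien-1-yl]-4,4,5,5-tetramethyl-1,3,2-dioxaborolane | CC(C)=CCC/C(C)=C/B1OC(C)(C)C(C)(C)O1 | intermediate
22 | lithium [(1E)-2,6-dimethylhepta-1,5-dien-1-yl](ethenyl)(2,3-dimethylbutane-2,3-diolato)borate | [Li+].CC(C)=CCC/C(C)=C/[B-]1(C=C)OC(C)(C)C(C)(C)O1 | intermediate (not isolated)
23 | tri(propan-2-yl){[(2R)-2,8-dimethyl-2-[(3E,6R,7E)-4,8,12-trimethyl-6-(4,4,5,5-tetramethyl-1,3,2-dioxaborolan-2-yl)trideca-3,7,11-trien-1-yl]-2H-chromen-6-yl]oxy}silane | CC(C)=CCC/C(C)=C/[C@H](B1OC(C)(C)C(C)(C)O1)C/C(C)=C/CC[C@]2(C)C=Cc3cc(O[Si](C(C)C)(C(C)C)C(C)C)cc(C)c3O2 | intermediate (not isolated)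
24 | (3E,6R,7E)-1-[(2R)-2,8-dimethyl-6-{[tri(propan-2-yl)silyl]oxy}-2H-chromen-2-yl]-4,8,12-trimethyltrideca-3,7,11-trien-6-ol | CC(C)=CCC/C(C)=C/[C@H](O)C/C(C)=C/CC[C@]1(C)C=Cc2cc(O[Si](C(C)C)(C(C)C)C(C)C)cc(C)c2O1 | intermediate
25 | (2R)-2-[(3E,6R,7E)-6-hydroxy-4,8,12-trimethyltrideca-3,7,11-trien-1-yl]-2,8-dimethyl-2H-chromen-6-ol | CC(C)=CCC/C(C)=C/[C@H](O)C/C(C)=C/CC[C@]1(C)C=Cc2cc(O)cc(C)c2O1 | target

**Step count and risks**

Total step count: 14. Longest linear sequence: 12 steps (steps 1–10, 13, 14).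

Steps most likely to fail:

1. Step 13. The risk is that direct alkenyl transfer from borate 22 to palladium (a plain Suzuki-type coupling) outruns the 1,2-metallate shift, or that the facial control at C6' is insufficient. The fallback makes the same C5'–C4' bond by enolate alkenylation and sets C6' by reduction; it sets out from 19 and 17 and comes back at 24. Alane 20, made from 19 as in step 12, would be acylated with acetyl chloride (Pd(PPh3)4 cat., CH2Cl2, 0 °C) to (3E)-4,8-dimethylnona-3,7-dien-2-one F1. Kinetic deprotonation at the methyl group (LiHMDS, THF, −78 °C) would give lithium (3E)-4,8-dimethylnona-1,3,7-trien-2-olate F2. Palladium-catalysed ketone α-alkenylation with 17 (Pd2(dba)3, P(t-Bu)3, THF, rt) should give (2R)-2-[(3E,7E)-4,8,12-trimethyl-6-oxotrideca-3,7,11-trien-1-yl]-2,8-dimethyl-6-{[tri(propan-2-yl)silyl]oxy}-2H-chromene F3. Corey–Bakshi–Shibata reduction ((S)-2-methyl-CBS-oxazaborolidine, BH3·SMe2, THF, −40 °C), with the conjugated alkenyl group as the large substituent, should then give 24 with 6'R configuration.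

2. Step 9. The risk is incomplete regiochemical equilibration, which leaves zirconium partly on C3' and gives a 3-bromo regioisomer that is hard to separate. The fallback fixes regiochemistry by olefination instead of hydrometalation; it sets out from aldehyde 11 and comes back at 16, so steps 7 and 8 are not needed. A boron–Wittig reaction of 11 with lithiated 1,1-bis(4,4,5,5-tetramethyl-1,3,2-dioxaborolan-2-yl)ethane (LiTMP, THF, 0 °C) should place the remaining boryl group anti to the chain and give tri(propan-2-yl){[(2R)-2,8-dimethyl-2-[(3Z)-4-(4,4,5,5-tetramethyl-1,3,2-dioxaborolan-2-yl)pent-3-en-1-yl]-3,4-dihydro-2H-chromen-6-yl]oxy}silane F4. Bromodeboronation with retention (CuBr2, MeOH/H2O, 60 °C) would give 16.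

3. Step 10. The risk is oxidative loss of the silyl ether to a quinone, attack at the 8-methyl group, or slow hydride abstraction that forces longer heating and erodes C2. The fallback runs the dehydrogenation on the aryl acetate, the electron-poorer substrate class for which this oxidation is best established; it sets out from 16 and comes back at 17. Desilylation (Bu4NF, THF) would give (2R)-2-[(3E)-4-bromopent-3-en-1-yl]-2,8-dimethyl-3,4-dihydro-2H-chromen-6-ol F5. Acetylation (Ac2O, pyridine) would give (2R)-2-[(3E)-4-bromopent-3-en-1-yl]-2,8-dimethyl-3,4-dihydro-2H-chromen-6-yl acetate F6. DDQ (benzene, 80 °C, dark) would give (2R)-2-[(3E)-4-bromopent-3-en-1-yl]-2,8-dimethyl-2H-chromen-6-yl acetate F7. Methanolysis (K2CO3, MeOH, 0 °C) would give (2R)-2-[(3E)-4-bromopent-3-en-1-yl]-2,8-dimethyl-2H-chromen-6-ol F8, and silylation (TIPSCl, imidazole, DMF) would return 17.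

Further compounds
F1 | step 13 | (3E)-4,8-dimethylnona-3,7-dien-2-one | CC(C)=CCC/C(C)=C/C(C)=O
F2 | step 13 | lithium (3E)-4,8-dimethylnona-1,3,7-trien-2-olate | [Li]OC(=C)/C=C(\C)CCC=C(C)C
F3 | step 13 | (2R)-2-[(3E,7E)-4,8,12-trimethyl-6-oxotrideca-3,7,11-trien-1-yl]-2,8-dimethyl-6-{[tri(propan-2-yl)silyl]oxy}-2H-chromene | CC(C)=CCC/C(C)=C/C(=O)C/C(C)=C/CC[C@]1(C)C=Cc2cc(O[Si](C(C)C)(C(C)C)C(C)C)cc(C)c2O1
F4 | step 9 | tri(propan-2-yl){[(2R)-2,8-dimethyl-2-[(3Z)-4-(4,4,5,5-tetramethyl-1,3,2-dioxaborolan-2-yl)pent-3-en-1-yl]-3,4-dihydro-2H-chromen-6-yl]oxy}silane | Cc1cc(O[Si](C(C)C)(C(C)C)C(C)C)cc2CC[C@@](C)(CC/C=C(\C)B3OC(C)(C)C(C)(C)O3)Oc12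
F5 | step 10 | (2R)-2-[(3E)-4-bromopent-3-en-1-yl]-2,8-dimethyl-3,4-dihydro-2H-chromen-6-ol | Cc1cc(O)cc2CC[C@@](C)(CC/C=C(\C)Br)Oc12
F6 | step 10 | (2R)-2-[(3E)-4-bromopent-3-en-1-yl]-2,8-dimethyl-3,4-dihydro-2H-chromen-6-yl acetate | Cc1cc(OC(C)=O)cc2CC[C@@](C)(CC/C=C(\C)Br)Oc12
F7 | step 10 | (2R)-2-[(3E)-4-bromopent-3-en-1-yl]-2,8-dimethyl-2H-chromen-6-yl acetate | Cc1cc(OC(C)=O)cc2C=C[C@@](C)(CC/C=C(\C)Br)Oc12
F8 | step 10 | (2R)-2-[(3E)-4-bromopent-3-en-1-yl]-2,8-dimethyl-2H-chromen-6-ol | Cc1cc(O)cc2C=C[C@@](C)(CC/C=C(\C)Br)Oc12
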